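**Retrosynthetic overview**

1. Target 29 comes from tricyclic methyl enol ether 24 by C3 aroylation and global deprotection; 24 comes from tricyclic aldehyde 21 by Wittig olefination (C7 prenyl), allyl-to-prenyl cross-metathesis (C1) and dehydration of a tertiary alcohol (C12 isopropenyl).
2. Key disconnection C7–C8, closing ring B (C1, C8, C7, C6, C5, C9): 21 from spiro enal 20 by a hydrogen-atom-transfer-initiated 6-exo radical conjugate addition. The enabling feature is the gem-dimethyl quaternary C8 on the quaternary bridgehead C1 (the H-atom adduct of an isopropenyl group), which faces, 1,3-diaxially across the C9 carbonyl of ring A, the prenyl-bearing C7 (the β-carbon of an (E)-enal whose CHO is the Wittig retron of the prenyl group).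
3. 20 comes from aryl bis-carbonate 17 by one palladium cascade: dearomative allylic alkylation at C5 closes ring C (C5–C6 bond), then an O-to-C allyl shift makes C1 quaternary.
4. 17 comes from isopropenylphenol 14 (from 2,6-dihydroxy-4-methoxyacetophenone) and lactol 11, which carries C6, C7 and C10–C16 and is made from (R)-α-terpineol (C12 stereocentre; its tertiary alcohol masks the C12 isopropenyl group); C6 is set by CBS reduction.
5. Order of ring formation: ring A (aromatic from the start, dearomatised in step 10), then ring C (seven-membered, step 10), then ring B (step 12).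

Key step: step 12

Numbering used for all spiro and tricyclic compounds: C1–C9 are the bicyclo[3.3.1]nonane atoms of the target (C1 and C5 bridgeheads, C2–C4 in ring A, C6–C8 in ring B, C9 the bridging carbonyl, C8 the gem-dimethyl carbon); C10–C14 complete ring C (C5, C6, C10, C11, C12, C13, C14); C15 and C16 are the first two side-chain carbons on C7. Descriptors refer to this numbering; at C1 and C12 the CIP letter changes between intermediates while the spatial arrangement stays the same.

Assumption: the CBS reduction treats the alkenyl arm of enone 7 as the large substituent, and the palladium-mediated ring closure proceeds with net retention at C6 (ionisation and attack both anti to palladium).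

**Route**

Step 1
Reactants: 1 (R)-(+)-α-terpineol
Product: 3 (4R)-5,5-dimethyl-4-(3-oxobutyl)oxolan-2-one, via hydroxy keto acid 2 (not isolated)
Conditions: RuCl3·xH2O (2 mol %), NaIO4 (4 equiv), CCl4/MeCN/H2O, rt; 1 M HCl work-up
Reagents that add atoms: sodium periodate, [Na+].[O-]I(=O)(=O)=O
Why: RuO4 generated in the flask cleaves the trisubstituted ring alkene to a methyl ketone and a carboxylic acid (oxidative alkene cleavage), and the γ-hydroxy acid should lactonise on acidic work-up, leaving the stereocentre (future C12) untouched.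

Step 2
Reactants: 3 (4R)-5,5-dimethyl-4-(3-oxobutyl)oxolan-2-one; 4 2,2-dimethoxyacetaldehyde (anhydrous)
Product: 7 (4R)-4-[(4E)-6,6-dimethoxy-3-oxohex-4-en-1-yl]-5,5-dimethyloxolan-2-one, via aldol adduct 5 (not isolated), via mesylate 6 (not isolated)
Conditions: LiN(iPr)2 (1.05 equiv), THF, −78 °C; 4, −78 °C; then MsCl, Et3N, 0 °C to rt
Reagents that add atoms: none
Why: Kinetic deprotonation of the methyl ketone at CH3 (the lactone α-CH2 is less acidic), crossed aldol addition to the non-enolisable aldehyde and mesylation/E1cB elimination should give the (E)-enone (aldol condensation).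

Step 3
Reactants: 7 (4R)-4-[(4E)-6,6-dimethoxy-3-oxohex-4-en-1-yl]-5,5-dimethyloxolan-2-one
Product: 8 (4R)-4-[(3S,4E)-3-hydroxy-6,6-dimethoxyhex-4-en-1-yl]-5,5-dimethyloxolan-2-one
Conditions: (R)-2-methyl-CBS-oxazaborolidine (15 mol %), BH3·SMe2, toluene, −40 °C; MeOH quench
Reagents that add atoms: none
Why: Corey–Bakshi–Shibata 1,2-reduction of the enone, with the alkenyl arm as the large group, should deliver the (S)-carbinol (future C6–O), while lactone and acetal are inert to borane at this temperature.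

Step 4
Reactants: 8 (4R)-4-[(3S,4E)-3-hydroxy-6,6-dimethoxyhex-4-en-1-yl]-5,5-dimethyloxolan-2-one
Product: 10 (4R)-4-[(3S,4E)-3-hydroxy-6,6-dimethoxyhex-4-en-1-yl]-3,3,5,5-tetramethyloxolan-2-one, via monomethyl lactone 9 (not isolated)
Conditions: LiN(iPr)2 (2.2 equiv), THF, −78 °C, MeI; then LiN(iPr)2 (1.3 equiv), MeI, −78 to 0 °C
Reagents that add atoms: iodomethane, CI
Why: Two successive lactone enolate methylations (the lithium alkoxide is not methylated in THF at low temperature, as in Fráter–Seebach dianion alkylations) install the gem-dimethyl group of C13.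

Step 5
Reactants: 10 (4R)-4-[(3S,4E)-3-hydroxy-6,6-dimethoxyhex-4-en-1-yl]-3,3,5,5-tetramethyloxolan-2-one
Product: 11 (4R)-4-[(3S,4E)-3-hydroxy-6,6-dimethoxyhex-4-en-1-yl]-3,3,5,5-tetramethyloxolan-2-ol (anomeric mixture)
Conditions: i-Bu2AlH (2.2 equiv), CH2Cl2, −78 °C; Rochelle salt work-up
Reagents that add atoms: none
Why: Partial reduction of the hindered γ-lactone should stop at the lactol (stable tetrahedral aluminate at −78 °C), which is the masked C14 aldehyde.

Step 6
Reactants: 12 1-(2,6-dihydroxy-4-methoxyphenyl)ethan-1-one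
Product: 13 1-[2-hydroxy-4-methoxy-6-(prop-2-en-1-yloxy)phenyl]ethan-1-one
Conditions: allyl bromide (1.05 equiv), K2CO3, acetone, 56 °C
Reagents that add atoms: allyl bromide, C=CCBr
Why: Williamson etherification stops at the mono-ether because the remaining hydroxyl is held in the hydrogen bond to the acetyl group.

Step 7
Reactants: 13 1-[2-hydroxy-4-methoxy-6-(prop-2-en-1-yloxy)phenyl]ethan-1-one
Product: 14 5-methoxy-2-(prop-1-en-2-yl)-3-(prop-2-en-1-yloxy)phenol
Conditions: Ph3PCH3Br, KOtBu (3 equiv each), THF, 0 to 50 °C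
Reagents that add atoms: methyltriphenylphosphonium bromide, C[P+](c1ccccc1)(c1ccccc1)c1ccccc1.[Br-]
Why: Wittig methylenation of the o-hydroxyacetophenone with excess ylide (the phenoxide is tolerated) should give the 2-isopropenylphenol under base-only conditions.

Step 8
Reactants: 11 (4R)-4-[(3S,4E)-3-hydroxy-6,6-dimethoxyhex-4-en-1-yl]-3,3,5,5-tetramethyloxolan-2-ol; 14 5-methoxy-2-(prop-1-en-2-yl)-3-(prop-2-en-1-yloxy)phenol
Product: 16 2-[(3R,6S,7E)-6-hydroxy-3-(2-hydroxypropan-2-yl)-9,9-dimethoxy-2,2-dimethylnon-7-en-1-yl]-3-methoxy-6-(prop-1-en-2-yl)-5-(prop-2-en-1-yloxy)phenol, via benzylic carbinol 15 (not isolated)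
Conditions: 14 (2.2 equiv), EtMgBr, Et2O, 0 °C; solvent changed to CH2Cl2, 11, rt; then EtOH, NaBH4, 2 M NaOH, 60 °C
Reagents that add atoms: none
Why: The bromomagnesium phenoxide should add through its only free ortho carbon to the magnesium-bound open form of the lactol (ortho-specific hydroxyalkylation of magnesium phenoxides), and alkaline NaBH4 should then remove the benzylic oxygen by hydride addition to the ortho-quinone methide, a pathway that also reopens any cyclic benzylic ether formed with the tertiary hydroxyl.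

Step 9
Reactants: 16 2-[(3R,6S,7E)-6-hydroxy-3-(2-hydroxypropan-2-yl)-9,9-dimethoxy-2,2-dimethylnon-7-en-1-yl]-3-methoxy-6-(prop-1-en-2-yl)-5-(prop-2-en-1-yloxy)phenol
Product: 17 bis(methyl carbonate) of 16 (aryl O-carbonate and (6S)-allylic O-carbonate; tertiary alcohol free)
Conditions: ClCO2Me (3 equiv), pyridine, CH2Cl2, 0 °C
Reagents that add atoms: methyl chloroformate, COC(=O)Cl
Why: Chloroformate acylation takes the phenol and the secondary allylic alcohol but not the tertiary alcohol, which provides the allylic leaving group without touching C6.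

Step 10
Reactants: 17 bis(methyl carbonate) of 16
Product: 19 (1R,5S,6S,12R)-spiro dione: ring A = 1-allyl-4-methoxy-1-(prop-1-en-2-yl)cyclohex-3-ene-2,9-dione, spiro at C5 to ring C carrying (1E)-3,3-dimethoxyprop-1-enyl at C6, 2-hydroxypropan-2-yl at C12 and gem-dimethyl at C13, via spirodienone allyl ether 18 (not isolated)
Conditions: Pd(PPh3)4 (5 mol %), THF (0.005 M), 0 to 40 °C
Reagents that add atoms: none
Why: Zerovalent palladium ionises the allylic carbonate with inversion, the methoxide set free unmasks the phenoxide, and its substituted ortho carbon C5 attacks the allyl terminus C6 anti to palladium (intramolecular dearomative Tsuji–Trost alkylation, 7-exo closure of ring C, net retention at C6, with the phenoxide oxygen on C9 turned toward the cationic allyl unit and the methoxy flank toward C6–H); the O-allyl vinylogous ester so formed is ionised in turn and the diketone enolate is C-allylated at C1 on the face remote from C6 (palladium-catalysed O-to-C allyl transfer).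

Step 11
Reactants: 19 spiro dione acetal
Product: 20 (1R,5S,6S,12R)-spiro enal: as 19 but with (1E)-3-oxoprop-1-enyl at C6
Conditions: PPTS (cat.), acetone/H2O (10:1), 40 °C
Reagents that add atoms: water, O
Why: Mild acid-catalysed acetal hydrolysis unveils the (E)-enal, and the vinylogous ester, tertiary alcohol and alkenes tolerate pyridinium tosylate.

Step 12
Reactants: 20 spiro enal
Product: 21 (1R,5S,6S,7S,12R)-1-allyl-12-(2-hydroxypropan-2-yl)-4-methoxy-8,8,13,13-tetramethyl-7-(2-oxoethyl)-tricyclic 3-ene-2,9-dione (bicyclo[3.3.1]nonane of rings A and B with ring C fused at C5–C6)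
Conditions: Fe(acac)3 (30 mol %), PhSiH3 (2.5 equiv), EtOH/(CH2OH)2 (5:1), 60 °C, degassed, 0.01 M
Reagents that add atoms: none
Why: An iron hydride formed from Fe(acac)3 and PhSiH3 transfers a hydrogen atom to the CH2 terminus of the C1 isopropenyl group (Markovnikov HAT), and the tertiary, nucleophilic C8 radical adds to C7, the β-carbon of the enal, after which the α-formyl radical at C15 is reduced by divalent iron and protonated by ethanol. The closest known reaction type is the iron-mediated reductive olefin coupling in its intramolecular form (HAT-initiated Giese cyclisation), which is known to join a new quaternary carbon to a hindered neighbour. Ring B closes in the 6-exo-trig mode between the two 1,3-diaxial arms on C1 and C5 of ring A, which creates the bicyclo[3.3.1]nonane in the same event. The new stereocentre C7 is controlled by C6: the enal reacts in the rotamer with C6–H eclipsing the C7=C15 bond (minimal A(1,3) strain) and the tether through C5 forces attack on the face anti to C10, so the CH2CHO arm ends trans to C10, the arrangement that lets ring B adopt a boat with both groups pseudo-equatorial; C8 becomes a non-stereogenic quaternary carbon. The step needs HAT at the 1,1-disubstituted alkene rather than at the allyl group or the enal, and cyclisation faster than reduction or a 1,2-acyl shift of the radical; this is secured because the only other isopropenyl group of the target is masked as the C12 tertiary alcohol, the acceptor is an activated enal held within reach, and C1 is already quaternary so that no bridgehead enol is required.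

Step 13
Reactants: 21 tricyclic aldehyde
Product: 22 (1R,5S,6S,7S,12R)-1-allyl-12-(2-hydroxypropan-2-yl)-4-methoxy-8,8,13,13-tetramethyl-7-(3-methylbut-2-en-1-yl)-tricyclic 3-ene-2,9-dione
Conditions: Me2CHPPh3I, n-BuLi, THF, 0 °C; then 21, −78 to 0 °C
Reagents that add atoms: isopropyltriphenylphosphonium iodide, CC(C)[P+](c1ccccc1)(c1ccccc1)c1ccccc1.[I-]
Why: Wittig olefination of the aldehyde with the unstabilised isopropylidene ylide, chemoselective over the hindered non-enolisable C9 ketone and the vinylogous ester, completes the C7 prenyl group.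

Step 14
Reactants: 22 C7-prenyl tricycle
Product: 23 (1R,5S,6S,7S,12R)-12-(2-hydroxypropan-2-yl)-4-methoxy-8,8,13,13-tetramethyl-1,7-bis(3-methylbut-2-en-1-yl)-tricyclic 3-ene-2,9-dione
Conditions: second-generation Grubbs catalyst RuCl2(=CHPh)(PCy3)(H2IMes) (5 mol %), 2-methylbut-2-ene/CH2Cl2, 40 °C
Reagents that add atoms: 2-methylbut-2-ene, CC=C(C)C
Why: Olefin cross-metathesis converts the terminal allyl group into prenyl (the standard allyl-to-prenyl exchange on such cores); the existing prenyl group reacts degenerately and no 1,1-disubstituted alkene is present yet.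

Step 15
Reactants: 23 bis-prenyl tertiary alcohol
Product: 24 (1R,5S,6S,7S,12S)-4-methoxy-8,8,13,13-tetramethyl-1,7-bis(3-methylbut-2-en-1-yl)-12-(prop-1-en-2-yl)-tricyclic 3-ene-2,9-dione
Conditions: Burgess reagent (methyl N-(triethylammoniosulfonyl)carbamate), toluene, 60 °C
Reagents that add atoms: none
Why: Burgess syn-dehydration of the tertiary alcohol should go toward a methyl group (six accessible hydrogens) and not toward the hindered C12–H, whose loss would give a tetrasubstituted alkene clashing with the C13 gem-dimethyl group.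

Step 16
Reactants: 25 3,4-dihydroxybenzoic acid
Product: 26 tert-butyldimethylsilyl 3,4-bis[(tert-butyldimethylsilyl)oxy]benzoate
Conditions: TBSCl (3.5 equiv), imidazole, DMF, rt
Reagents that add atoms: tert-butyl(chloro)dimethylsilane, CC(C)(C)[Si](C)(C)Cl
Why: Exhaustive silylation protects both phenols and gives the silyl ester needed for direct conversion into the acid chloride.

Step 17
Reactants: 26 tert-butyldimethylsilyl 3,4-bis[(tert-butyldimethylsilyl)oxy]benzoate
Product: 27 3,4-bis[(tert-butyldimethylsilyl)oxy]benzoyl chloride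
Conditions: (COCl)2, DMF (cat.), CH2Cl2, 0 °C to rt
Reagents that add atoms: oxalyl chloride, O=C(Cl)C(=O)Cl
Why: The Vilsmeier-type chloride from oxalyl chloride and DMF converts the silyl ester directly into the acid chloride under neutral conditions that keep the aryl silyl ethers.

Step 18
Reactants: 24 tricyclic methyl enol ether; 27 3,4-bis[(tert-butyldimethylsilyl)oxy]benzoyl chloride
Product: 28 (1S,5S,6S,7S,12S)-3-{3,4-bis[(tert-butyldimethylsilyl)oxy]benzoyl}-4-methoxy-8,8,13,13-tetramethyl-1,7-bis(3-methylbut-2-en-1-yl)-12-(prop-1-en-2-yl)-tricyclic 3-ene-2,9-dione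
Conditions: lithium 2,2,6,6-tetramethylpiperidide (from the amine and n-BuLi), THF, −78 °C; then 27, −78 to −40 °C
Reagents that add atoms: none
Why: With both bridgeheads quaternary, the only acidic site is the vinylic C3–H of the vinylogous ester, and the resulting vinyllithium is C-acylated by the acid chloride (the usual late C3 acylation of such cores).

Step 19
Reactants: 28 silyl-protected aroyl methyl enol ether
Product: 29 target, (1S,5S,6S,7S,12S)-3-(3,4-dihydroxybenzoyl)-4-hydroxy-8,8,13,13-tetramethyl-1,7-bis(3-methylbut-2-en-1-yl)-12-(prop-1-en-2-yl)-tricyclic 3-ene-2,9-dione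
Conditions: LiOH (aq.), 1,4-dioxane, 90 °C, degassed; 1 M HCl work-up
Reagents that add atoms: lithium hydroxide, [Li+].[OH-]
Why: Hydroxide cleaves the methyl vinylogous ester by addition–elimination at C4 and the two aryl silyl ethers at silicon, and acidification should give the enolised β-triketone and the free catechol.

**Compound list**

1 | (R)-(+)-α-terpineol, 2-[(1R)-4-methylcyclohex-3-en-1-yl]propan-2-ol | CC1=CC[C@@H](CC1)C(C)(C)O | starting material
2 | (3R)-3-(2-hydroxypropan-2-yl)-6-oxoheptanoic acid | CC(=O)CC[C@H](CC(=O)O)C(C)(C)O | intermediate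
3 | (4R)-5,5-dimethyl-4-(3-oxobutyl)oxolan-2-one | CC(=O)CC[C@@H]1CC(=O)OC1(C)C | intermediate
4 | 2,2-dimethoxyacetaldehyde | COC(OC)C=O | starting material
5 | (4R)-4-(5-hydroxy-6,6-dimethoxy-3-oxohexyl)-5,5-dimethyloxolan-2-one (carbinol epimers) | CC1(C)OC(=O)C[C@H]1CCC(=O)CC(O)C(OC)OC | intermediate
6 | methanesulfonate of 5 | CC1(C)OC(=O)C[C@H]1CCC(=O)CC(OS(C)(=O)=O)C(OC)OC | intermediate
7 | (4R)-4-[(4E)-6,6-dimethoxy-3-oxohex-4-en-1-yl]-5,5-dimethyloxolan-2-one | CC1(C)OC(=O)C[C@H]1CCC(=O)/C=C/C(OC)OC | intermediate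
8 | (4R)-4-[(3S,4E)-3-hydroxy-6,6-dimethoxyhex-4-en-1-yl]-5,5-dimethyloxolan-2-one | CC1(C)OC(=O)C[C@H]1CC[C@H](O)/C=C/C(OC)OC | intermediate
9 | (4R)-4-[(3S,4E)-3-hydroxy-6,6-dimethoxyhex-4-en-1-yl]-3,5,5-trimethyloxolan-2-one (C3 epimers) | CC1(C)OC(=O)C(C)[C@H]1CC[C@H](O)/C=C/C(OC)OC | intermediate
10 | (4R)-4-[(3S,4E)-3-hydroxy-6,6-dimethoxyhex-4-en-1-yl]-3,3,5,5-tetramethyloxolan-2-one | CC1(C)OC(=O)C(C)(C)[C@H]1CC[C@H](O)/C=C/C(OC)OC | intermediate
11 | (4R)-4-[(3S,4E)-3-hydroxy-6,6-dimethoxyhex-4-en-1-yl]-3,3,5,5-tetramethyloxolan-2-ol (anomers) | CC1(C)OC(O)C(C)(C)[C@H]1CC[C@H](O)/C=C/C(OC)OC | intermediate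
12 | 1-(2,6-dihydroxy-4-methoxyphenyl)ethan-1-one | CC(=O)c1c(O)cc(OC)cc1O | starting material
13 | 1-[2-hydroxy-4-methoxy-6-(prop-2-en-1-yloxy)phenyl]ethan-1-one | CC(=O)c1c(O)cc(OC)cc1OCC=C | intermediate
14 | 5-methoxy-2-(prop-1-en-2-yl)-3-(prop-2-en-1-yloxy)phenol | C=C(C)c1c(O)cc(OC)cc1OCC=C | intermediate
15 | 2-[(3R,6S,7E)-1,6-dihydroxy-3-(2-hydroxypropan-2-yl)-9,9-dimethoxy-2,2-dimethylnon-7-en-1-yl]-3-methoxy-6-(prop-1-en-2-yl)-5-(prop-2-en-1-yloxy)phenol (C1′ epimers) | COC(OC)/C=C/[C@@H](O)CC[C@@H](C(C)(C)O)C(C)(C)C(O)c1c(O)c(C(C)=C)c(OCC=C)cc1OC | intermediate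
16 | 2-[(3R,6S,7E)-6-hydroxy-3-(2-hydroxypropan-2-yl)-9,9-dimethoxy-2,2-dimethylnon-7-en-1-yl]-3-methoxy-6-(prop-1-en-2-yl)-5-(prop-2-en-1-yloxy)phenol | COC(OC)/C=C/[C@@H](O)CC[C@@H](C(C)(C)O)C(C)(C)Cc1c(O)c(C(C)=C)c(OCC=C)cc1OC | intermediate
17 | bis(methyl carbonate) of 16 (aryl and (6S)-allylic O-carbonates) | COC(OC)/C=C/[C@@H](OC(=O)OC)CC[C@@H](C(C)(C)O)C(C)(C)Cc1c(OC(=O)OC)c(C(C)=C)c(OCC=C)cc1OC | intermediate
18 | (5S,6S,12R)-spirodienone allyl ether: ring A = 4-methoxy-1-(prop-1-en-2-yl)-2-(prop-2-en-1-yloxy)cyclohexa-1,3-dien-9-one, spiro at C5 to ring C (C6 (1E)-3,3-dimethoxyprop-1-enyl, C12 2-hydroxypropan-2-yl, C13 gem-dimethyl) | CC(C)(O)[C@@H]1CC[C@@H](/C=C/C(OC)OC)[C@]2(CC1(C)C)C(=O)C(C(C)=C)=C(OCC=C)C=C2OC | intermediate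
19 | (1R,5S,6S,12R)-spiro dione acetal: ring A = 1-allyl-4-methoxy-1-(prop-1-en-2-yl)cyclohex-3-ene-2,9-dione, isopropenyl on C1 cis to C6, ring C as in 18 | CC(C)(O)[C@@H]1CC[C@@H](/C=C/C(OC)OC)[C@]2(CC1(C)C)C(=O)[C@](CC=C)(C(C)=C)C(=O)C=C2OC | intermediate
20 | (1R,5S,6S,12R)-spiro enal: as 19 with (1E)-3-oxoprop-1-enyl at C6 | CC(C)(O)[C@@H]1CC[C@@H](/C=C/C=O)[C@]2(CC1(C)C)C(=O)[C@](CC=C)(C(C)=C)C(=O)C=C2OC | intermediate
21 | (1R,5S,6S,7S,12R)-1-allyl-12-(2-hydroxypropan-2-yl)-4-methoxy-8,8,13,13-tetramethyl-7-(2-oxoethyl)-tricyclic 3-ene-2,9-dione | CC(C)(O)[C@@H]1CC[C@H]2[C@H](CC=O)C(C)(C)[C@]3(CC=C)C(=O)C=C(OC)[C@@]2(CC1(C)C)C3=O | intermediate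
22 | (1R,5S,6S,7S,12R)-1-allyl-12-(2-hydroxypropan-2-yl)-4-methoxy-8,8,13,13-tetramethyl-7-(3-methylbut-2-en-1-yl)-tricyclic 3-ene-2,9-dione | CC(C)(O)[C@@H]1CC[C@H]2[C@H](CC=C(C)C)C(C)(C)[C@]3(CC=C)C(=O)C=C(OC)[C@@]2(CC1(C)C)C3=O | intermediate
23 | (1R,5S,6S,7S,12R)-12-(2-hydroxypropan-2-yl)-4-methoxy-8,8,13,13-tetramethyl-1,7-bis(3-methylbut-2-en-1-yl)-tricyclic 3-ene-2,9-dione | CC(C)(O)[C@@H]1CC[C@H]2[C@H](CC=C(C)C)C(C)(C)[C@]3(CC=C(C)C)C(=O)C=C(OC)[C@@]2(CC1(C)C)C3=O | intermediate
24 | (1R,5S,6S,7S,12S)-4-methoxy-8,8,13,13-tetramethyl-1,7-bis(3-methylbut-2-en-1-yl)-12-(prop-1-en-2-yl)-tricyclic 3-ene-2,9-dione | C=C(C)[C@@H]1CC[C@H]2[C@H](CC=C(C)C)C(C)(C)[C@]3(CC=C(C)C)C(=O)C=C(OC)[C@@]2(CC1(C)C)C3=O | intermediate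
25 | 3,4-dihydroxybenzoic acid | O=C(O)c1ccc(O)c(O)c1 | starting material
26 | tert-butyldimethylsilyl 3,4-bis[(tert-butyldimethylsilyl)oxy]benzoate | CC(C)(C)[Si](C)(C)OC(=O)c1ccc(O[Si](C)(C)C(C)(C)C)c(O[Si](C)(C)C(C)(C)C)c1 | intermediate
27 | 3,4-bis[(tert-butyldimethylsilyl)oxy]benzoyl chloride | O=C(Cl)c1ccc(O[Si](C)(C)C(C)(C)C)c(O[Si](C)(C)C(C)(C)C)c1 | intermediate
28 | (1S,5S,6S,7S,12S)-3-{3,4-bis[(tert-butyldimethylsilyl)oxy]benzoyl}-4-methoxy-8,8,13,13-tetramethyl-1,7-bis(3-methylbut-2-en-1-yl)-12-(prop-1-en-2-yl)-tricyclic 3-ene-2,9-dione | C=C(C)[C@@H]1CC[C@H]2[C@H](CC=C(C)C)C(C)(C)[C@]3(CC=C(C)C)C(=O)C(C(=O)c4ccc(O[Si](C)(C)C(C)(C)C)c(O[Si](C)(C)C(C)(C)C)c4)=C(OC)[C@@]2(CC1(C)C)C3=O | intermediate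
29 | (1S,5S,6S,7S,12S)-3-(3,4-dihydroxybenzoyl)-4-hydroxy-8,8,13,13-tetramethyl-1,7-bis(3-methylbut-2-en-1-yl)-12-(prop-1-en-2-yl)-tricyclic 3-ene-2,9-dione | C=C(C)[C@@H]1CC[C@H]2[C@H](CC=C(C)C)C(C)(C)[C@]3(CC=C(C)C)C(=O)C(C(=O)c4ccc(O)c(O)c4)=C(O)[C@@]2(CC1(C)C)C3=O | target

**Step count and risks**

Total step count: 19. Longest linear sequence: 15 steps (steps 1–5, 8–15, 18 and 19).

Steps most likely to fail:

Step 10. The ring closure may show poor facial control at C5 (the two oxygen-bearing flanks of the arene differ only as phenoxide versus methoxy), the seven-membered closure may be slow enough for the aryl allyl ether to ionise first, and the allyl transfer may not discriminate the faces at C1. The fallback sets out from 16 and comes back at 19 without palladium. Chlorination of the allylic alcohol with inversion (Ph3P, hexachloroacetone, CH2Cl2, −20 °C) should give the allylic chloride F3. LiN(SiMe3)2 in THF (−78 to 0 °C, high dilution) should effect alkylative dearomatisation by direct SN2 attack of the lithium phenoxide carbon C5 (second inversion, tight lithium-bound transition state) to give 18, now isolated. A thermal Claisen rearrangement of 18 (toluene, 100 °C, chair transition state from O2 to C1) then gives 19.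

Step 12. Hydrogen-atom transfer may also occur at the allyl group or the enal, the β-dicarbonyl radical may undergo a 1,2-acyl (Dowd–Beckwith) shift before it cyclises, and the facial selectivity at C7 may be lower than argued. The fallback sets out from 19 and comes back at 21, separating radical generation from the acceptor. Cobalt-catalysed Markovnikov hydrochlorination of the isopropenyl group while the enal is still masked (Co(BF4)2·6H2O with a salen-type ligand, PhSiH3, TsCl, EtOH, rt) should give the tertiary chloride F4. Acetal hydrolysis (PPTS, acetone/H2O) gives the chloro enal F5, and slow addition of Bu3SnH/AIBN in benzene at 80 °C should effect the same 6-exo Giese cyclisation to 21.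

Step 8. The hindered, strongly lactol-stabilised aldehyde may not add to the magnesium phenoxide, or the quinone methide may be captured by the tertiary hydroxyl as a cyclic benzylic ether faster than hydride reduces it. The fallback sets out from 11 and 12 and comes back at 16, moving the C–C bond formation to the symmetric acetophenone. A three-component reductive alkylation of 12 with 11 (L-proline cat., diethyl 2,6-dimethyl-1,4-dihydropyridine-3,5-dicarboxylate, CH2Cl2/EtOH, 40 °C; Mannich-type ortho attack, then transfer hydrogenation of the quinone methide) should give the C-alkylated acetophenone F1. Allyl bromide/K2CO3 should etherify the less hindered hydroxyl, remote from the new neopentyl arm, to give the allyl ether F2, and Wittig methylenation with excess Ph3P=CH2 returns 16.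

Further compounds

F1 | step 8 | 1-{2,6-dihydroxy-3-[(3R,6S,7E)-6-hydroxy-3-(2-hydroxypropan-2-yl)-9,9-dimethoxy-2,2-dimethylnon-7-en-1-yl]-4-methoxyphenyl}ethan-1-one | COC(OC)/C=C/[C@@H](O)CC[C@@H](C(C)(C)O)C(C)(C)Cc1c(O)c(C(C)=O)c(O)cc1OC
F2 | step 8 | 1-{2-hydroxy-3-[(3R,6S,7E)-6-hydroxy-3-(2-hydroxypropan-2-yl)-9,9-dimethoxy-2,2-dimethylnon-7-en-1-yl]-4-methoxy-6-(prop-2-en-1-yloxy)phenyl}ethan-1-one | COC(OC)/C=C/[C@@H](O)CC[C@@H](C(C)(C)O)C(C)(C)Cc1c(O)c(C(C)=O)c(OCC=C)cc1OC
F3 | step 10 | 2-[(3R,6R,7E)-6-chloro-3-(2-hydroxypropan-2-yl)-9,9-dimethoxy-2,2-dimethylnon-7-en-1-yl]-3-methoxy-6-(prop-1-en-2-yl)-5-(prop-2-en-1-yloxy)phenol | COC(OC)/C=C/[C@H](Cl)CC[C@@H](C(C)(C)O)C(C)(C)Cc1c(O)c(C(C)=C)c(OCC=C)cc1OC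
F4 | step 12 | (1R,5S,6S,12R)-spiro dione acetal with 2-chloropropan-2-yl in place of isopropenyl at C1 | CC(C)(O)[C@@H]1CC[C@@H](/C=C/C(OC)OC)[C@]2(CC1(C)C)C(=O)[C@](CC=C)(C(C)(C)Cl)C(=O)C=C2OC
F5 | step 12 | (1R,5S,6S,12R)-spiro enal with 2-chloropropan-2-yl in place of isopropenyl at C1 | CC(C)(O)[C@@H]1CC[C@@H](/C=C/C=O)[C@]2(CC1(C)C)C(=O)[C@](CC=C)(C(C)(C)Cl)C(=O)C=C2OC
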